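Readings and results are calculated for an exercise.

Of the first portion of substrate, 3.0% of the whole charge is left at 15.0 min in the east run of this flask, down from 17.1% at 4.00 min.

- east: substrate 0.010 M (in portions, 3); reagent 0.012 M; initiator 50 µM; the very flask that is asked about, followed so far; portions every 15 min
- flask: substrate 0.010 M (in portions, 3); reagent 0.0120 M; initiator 50 µM; time 50 min; the portions of substrate follow each other after 15 min, the first at the start

- east (time / min: product / %, substrate / %): 4.00: 15.4, 17.1; 8.00: 23.9, 9.3; 12.0: 28.7, 4.7; 15.0: 30.7, 3.0; 20.0: 50.2, 16.7

(scatter of a reading: 0.3 percentage points)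

- concentration of product at 50 min, in M
- concentration of substrate at 50 min, in M

I work with what is left. Those two readings give a loss of 0.158 min⁻¹, a pseudo-first-order rate constant. Across the second addition the readings give 0.155 min⁻¹, close to it though reagent has been consumed, so I carry the first figure forward.

At 50 min I reckon the fraction left at 1.55%, the mean over the 3 portions of e to the power of minus rate constant times the portion's age. So I commit to 1.55 × 10⁻⁴ M of substrate and 0.00984 M of product. Reagent was not read, so I assume one reagent per product; that product then takes less than the 0.0120 M of reagent charged, and I take substrate as the limiting reagent.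

The forecast gives 0.0098 M of product and 1.900 × 10⁻⁴ M of substrate, more substrate than mine, and adds “the range is skewed towards more substrate”.

The flask gives 0.00978 M of product and 2.16 × 10⁻⁴ M of substrate, which is 2.16% of the charge against my 1.55%.

initiator → 2 initiating radical (k = 1.10 × 10⁻⁴ s⁻¹); substrate + initiating radical ⇌ chain carrier (K = 7.70 × 10⁷ M⁻¹, k = 2.80 × 10⁵ M⁻¹ s⁻¹); reagent + chain carrier → product + initiating radical (k = 1.10 × 10⁵ M⁻¹ s⁻¹); 2 initiating radical → ended chains (k = 5.90 × 10⁷ M⁻¹ s⁻¹) In this flask reagent still stands at 18.5% of its own charge at 50.0 min. The neighbour flask with 0.017 M of substrate needs, at one reagent per product, 0.0167 M of reagent to reach my fraction left, more than its 0.0120 M; that charge of reagent covers all but 29.4% of its substrate, and that neighbour flask ends with reagent at 0% and free substrate at 29.4%.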